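# Synthesis proposal for CNP0267808.2 by anti-carbomagnesiation and CO2 capture

Abbreviations: TBS = tert-butyldimethylsilyl, PMB = 4-methoxybenzyl. Locants C1–C17 defined in the analysis are used in the names of the later compounds.

## Analysis of the target

- **Ring system.** The target is a 5-8-3 tricycle. The cyclooctene C1–C8 shares its C2=C3 bond with a butenolide (O–C10H2 on C2, C11=O on C3) and its C4–C5 bond with a cyclopropane (methylene C9). C6 carries a methyl group, C8 a free hydroxyl, and C1 a branched chain: C12 (CH) bears C13 (CH2OAc) and the arm C14–C15–C16=C17(CH3)2.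
- **Stereocentres.** There are six: C1 (R), C4 (R), C5 (R), C6 (S), C8 (S) and C12 (S). On the eight-membered ring the C12 branch, the C8 hydroxyl and C9 lie on one face and the C6 methyl on the other. C12 and C1 relate as the trans-3,4 pair of a five-membered ring closed through O13 and C8, which the route uses as a handle.
- **Sensitive groups.** C1–H is allylic and γ to the lactone carbonyl, and becomes strongly acidic whenever C8 is a carbonyl. The butenolide can be deprotonated at C10. The primary acetate sits next to a free secondary alcohol. The cyclopropane is conjugated to the butenolide. The trisubstituted alkene would react with a C8 aldehyde (citronellal-type ene closure) and with hydrogenation catalysts.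
- **Difficulty.** The medium ring contains a tetrasubstituted alkene and a cis-cyclopropane. Any open-chain precursor with an alkenyl or acyl group cis to an alkenyl group on the cyclopropane can undergo [3,3] shifts (Cope, retro-Claisen). C1 has to be set next to an acyclic centre.
- **Feature used.** The butenolide unit C10–C2=C3–C11 is what results when a carbon group (C1) and CO2 add from opposite faces to a propargylic alcohol C10–C2≡C3. Anti addition places C1 cis to C4, the geometry the eight-membered ring needs, and divides the molecule into a cyclopropyl alkynol (C2–C7, C9, C10) and a side-chain alkenyl metal (C1, C8, C12–C16).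

## Retrosynthetic reasoning

**Chain end (C16=C17).** Target 39 is cut at the trisubstituted alkene to aldehyde 38 (Wittig olefination), which comes from alcohol 37 and silyl ether 36. The alkene is made last because a C8 aldehyde would close a six-membered ring onto it and the C6 hydrogenation would reduce it. A silyl-protected primary alcohol carries the chain end through the route.

**C6 methyl and C13 acetate.** 36 is traced to the C6-methylene compound 35 by hydroxyl-directed hydrogenation, in which O8 decides the face. 35 comes from diol 34 by acylation of the primary hydroxyl only.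

**Ring closure (C7–C8).** 34 is opened between C7 and C8 to lactol 32, a masked C8 aldehyde, by a type 2 carbonyl-ene reaction with the isopropenyl group on C5. This cut turns the cyclooctane into two simple groups held close by the cis alkene and the cis cyclopropane. The forward reaction delivers the C8 hydroxyl and a C6 methylene for the later reduction.

**C1 configuration.** 32 is the thermodynamic partner of lactol mixture 31, which forms when the PMB ether of aldehyde 29 is removed. In the five-membered lactol the substituents on C1 and C12 prefer to be trans, and this is the target configuration. 29 comes from alcohol 28, and 28 from diene 26 by copper-boryl 1,6-addition at C8 and oxidation. An electrophilic hydroboration would attack the isopropenyl group instead, so a nucleophilic borylation is used.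

**Key disconnection (C1–C2, C3–C11, O–C11).** Butenolide 26 is cut into alkynol 9, the alkenyl Grignard reagent 21 (from bromide 19) and CO2 (20). Cutting here removes the tetrasubstituted alkene and the lactone in one operation and makes the synthesis convergent. The forward reaction has to add the alkenyl group to C2 and the carboxyl to C3 in anti fashion.

**Alkynol 9.** 9 comes from silyl ether 8, and its isopropenyl group from methyl ketone 7. 7 comes from carbinol 6, made by hydroxyl-directed cyclopropanation of Z-enynol 5. 5 is assembled from alkenyl iodide 3 and alkyne 4, and 3 from iodoalkyne 2 and chiral-pool alcohol 1. The alkyne is in place before the cyclopropane carries a carbonyl, so no cis-alkenyl cyclopropyl aldehyde, which would racemise by retro-Claisen rearrangement, is ever formed.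

**Bromide 19.** 19 comes from alkyne 17 by Markovnikov hydroalumination (alane 18) and bromination. 17 comes from aldehyde 16, and 16 from alkene 15. C12 is set in 15 by asymmetric allylic alkylation of bromide 12 with Grignard reagent 14. 12 and 14 come from 10, 11 and 13.

## Alternatives that were turned down

**Alternative 1: photochemical ring expansion (de Mayo).**
- Disconnection: C2–C3 and C1–C8 are formed and C3–C8 is broken. The eight-membered ring grows out of the cyclopropane-fused β-keto ester A1, whose ester oxygen carries the side-chain alkyne, and gives C8 ketone A2.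
- Key step: irradiation adds the enol double bond of A1 across the tethered alkyne, and retro-aldol cleavage in the same operation expands the six-membered ring by two carbons.
- For: one step makes the butenolide, the tetrasubstituted alkene and the medium ring, and it avoids an end-to-end closure. C4, C5 and C6 are set beforehand on a rigid bicycle. On ring-forming economy it is stronger than the chosen route.
- Against:
  - The cycloaddition passes through a diradical with spin density on C3, next to the cyclopropane, which invites cyclopropylcarbinyl ring opening.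
  - The trisubstituted alkene of the chain is a competing 2π partner.
  - The ester tether prefers a conformation that holds the alkyne away from the enol.
  - A2 still lacks two ring stereocentres: C1 arrives as an epimer mixture and the C8 ketone needs a selective reduction.
- Comparison: the chosen strategy has only polar, thermal steps, keeps the cyclopropane away from radical centres, and is convergent.

**Alternative 2: type 2 carbonyl-ene closure as the main strategy.**
- Disconnection: C7–C8, from acetoxy aldehyde A3 to cyclooctanol A4 (A4 has the constitution of 35).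
- Key step: a Lewis acid makes the C8 aldehyde react with the isopropenyl group on C5, giving the C8 hydroxyl and an exocyclic methylene at C6.
- For: the chain is pre-folded by the cis alkene and the cis cyclopropane, the conditions are mild, and the C6 methylene is placed for a directed hydrogenation. As a ring-closing tactic it is as strong as anything in the chosen route, which takes it over in step 18.
- Against, as a strategy: it presupposes A3, a fully substituted butenolide with both appendages and an epimerisable C1, and it does not say how A3 is assembled or how C1 is controlled. Eight-membered ene closures are entropically demanding, and the isopropenylcyclopropane can ionise under Lewis acids.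
- Comparison: the chosen strategy supplies what this one leaves open. It builds the butenolide with the right alkene geometry in one convergent step and reaches a diene (26) from which the C8 oxidation level and the C1 configuration can both be set.

**Alternative 3: cyclopropene carbometalation and coupling.**
- Disconnection: C5–C6 and C3–C4. Cyclopropene A5, isopropenylmagnesium bromide A6 and bromobutenolide A7 give the cis-cyclopropane A8.
- Key step: copper-catalysed syn addition of A6 to A5, transmetalation to zinc and palladium-catalysed coupling with A7, all in one pot.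
- For: the cis geometry is secured by syn addition and a retentive coupling. C1, C12 and C8 (as an acetal) are already present in A7. The cyclopropane is made in one pot, against seven steps for alkynol 9, so on step count this alternative is stronger.
- Against:
  - C4 and C5 form without absolute control, and the remote centres of A7 cannot bias the coupling, so A8 would be a diastereomer mixture separated late.
  - Enantioselective carbometalation is established for substituted cyclopropenes, not for the parent A5, a gas that must be generated and handled cold.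
  - The acetate of A7 is exposed to Grignard and zinc reagents.
  - A8 is the same Cope-prone cis-dialkenylcyclopropane as 26.
- Comparison: the chosen strategy introduces C4 and C5 as a single enantiomer from 1 by substrate-directed cyclopropanation, so no diastereomers have to be separated after the fragments are joined.

Key step: step 13

Assumption: in step 9 the Taniaphos enantiomer is the one that gives the S-configured branched product 15; if its sense of induction with Grignard reagent 14 proves opposite, the antipodal ligand is used.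

Assumption: compounds 1, 4, 10, 11 and 13 are taken as purchasable.

## Route

Step 1
Reactants: 1 (S)-but-3-yn-2-ol
Product: 2 (S)-4-iodobut-3-yn-2-ol
Conditions: NIS, AgNO3 (10 mol%), acetone, rt, dark
Reagents that add atoms: N-iodosuccinimide, O=C1CCC(=O)N1I
Why: Silver-catalysed electrophilic iodination of the terminal alkyne C–H; the carbinol centre is untouched.

Step 2
Reactants: 2 (S)-4-iodobut-3-yn-2-ol
Product: 3 (2S,3Z)-4-iodobut-3-en-2-ol
Conditions: 2-nitrobenzenesulfonohydrazide, Et3N, THF/i-PrOH, rt
Reagents that add atoms: none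
Why: Diimide released from the sulfonohydrazide adds two hydrogens to the same face of the iodoalkyne (syn reduction) and so should give the Z alkenyl iodide; the C–I bond is not reduced under these metal-free conditions.

Step 3
Reactants: 3 (2S,3Z)-4-iodobut-3-en-2-ol; 4 tert-butyldimethyl(prop-2-yn-1-yloxy)silane
Product: 5 (2S,3Z)-7-[(TBS)oxy]hept-3-en-5-yn-2-ol
Conditions: Pd(PPh3)2Cl2 (2 mol%), CuI (4 mol%), i-Pr2NH, THF, rt
Reagents that add atoms: none
Why: Sonogashira coupling of an alkenyl iodide proceeds with retention of the Z geometry and tolerates the free secondary alcohol.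

Step 4
Reactants: 5 (2S,3Z)-7-[(TBS)oxy]hept-3-en-5-yn-2-ol
Product: 6 (1S)-1-[(1S,2R)-2-{3-[(TBS)oxy]prop-1-yn-1-yl}cyclopropyl]ethan-1-ol
Conditions: Et2Zn, CH2I2, CH2Cl2, −10 °C to rt
Reagents that add atoms: diiodomethane, ICI
Why: Hydroxyl-directed Simmons–Smith cyclopropanation (Furukawa conditions): in a Z allylic alcohol A(1,3) strain keeps the carbinol C–H in the alkene plane, so the zinc-bound oxygen of the S carbinol delivers CH2 to one face only (syn product) and fixes the two ring carbons as the future C4 and C5; the alkyne does not react with the carbenoid.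

Step 5
Reactants: 6 (1S)-1-[(1S,2R)-2-{3-[(TBS)oxy]prop-1-yn-1-yl}cyclopropyl]ethan-1-ol
Product: 7 1-[(1S,2R)-2-{3-[(TBS)oxy]prop-1-yn-1-yl}cyclopropyl]ethan-1-one
Conditions: Dess–Martin periodinane, CH2Cl2, 0 °C to rt
Reagents that add atoms: none
Why: Dess–Martin oxidation of a secondary alcohol; the carbinol centre has done its work and is erased, a cyclopropyl ketone does not enolise into the ring so the cis relationship holds, and an acyl group cis to an alkyne has no low-energy [3,3] pathway.

Step 6
Reactants: 7 1-[(1S,2R)-2-{3-[(TBS)oxy]prop-1-yn-1-yl}cyclopropyl]ethan-1-one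
Product: 8 tert-butyldimethyl({3-[(1R,2S)-2-(prop-1-en-2-yl)cyclopropyl]prop-2-yn-1-yl}oxy)silane
Conditions: Ph3PCH3Br, KOt-Bu, THF, 0 °C to rt
Reagents that add atoms: methyltriphenylphosphonium bromide, C[P+](c1ccccc1)(c1ccccc1)c1ccccc1.[Br-]
Why: Wittig methylenation of a methyl ketone; the isopropenyl group is made only after the carbonyl chemistry on the cyclopropane is finished, which avoids a cis-alkenyl cyclopropyl aldehyde that would racemise by retro-Claisen rearrangement.

Step 7
Reactants: 8 tert-butyldimethyl({3-[(1R,2S)-2-(prop-1-en-2-yl)cyclopropyl]prop-2-yn-1-yl}oxy)silane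
Product: 9 3-[(1R,2S)-2-(prop-1-en-2-yl)cyclopropyl]prop-2-yn-1-ol
Conditions: TBAF, THF, 0 °C
Reagents that add atoms: none
Why: Fluoride cleavage of a primary silyl ether; nothing else in 8 reacts.

Step 8
Reactants: 10 (E)-1,4-dibromobut-2-ene; 11 (4-methoxyphenyl)methanol
Product: 12 1-({[(2E)-4-bromobut-2-en-1-yl]oxy}methyl)-4-methoxybenzene
Conditions: NaH, THF, 0 °C to rt, 10 in threefold excess
Reagents that add atoms: none
Why: Williamson ether synthesis (SN2) at a primary allylic bromide; the excess of 10 limits double substitution and the E geometry is kept.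

Step 9
Reactants: 12 1-({[(2E)-4-bromobut-2-en-1-yl]oxy}methyl)-4-methoxybenzene; 13 (3-bromopropoxy)(tert-butyl)dimethylsilane
Product: 15 tert-butyl{[(4S)-4-{[(4-methoxybenzyl)oxy]methyl}hex-5-en-1-yl]oxy}dimethylsilane, via Grignard reagent 14 (not isolated)
Conditions: 13, Mg, Et2O, rt; then 12, CuBr·SMe2 (1 mol%), Taniaphos (1.2 mol%), CH2Cl2, −75 °C
Reagents that add atoms: none
Why: Copper-catalysed asymmetric allylic alkylation of an (E)-4-alkoxybut-2-enyl bromide with a primary alkyl Grignard reagent (SN2' attack); the chiral ferrocenyl diphosphine–copper complex selects the branched isomer and the face of C12, which becomes S.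

Step 10
Reactants: 15 tert-butyl{[(4S)-4-{[(4-methoxybenzyl)oxy]methyl}hex-5-en-1-yl]oxy}dimethylsilane
Product: 16 (2R)-5-[(TBS)oxy]-2-{[(4-methoxybenzyl)oxy]methyl}pentanal
Conditions: OsO4 (2 mol%), NaIO4, 2,6-lutidine, dioxane/H2O, rt
Reagents that add atoms: sodium periodate, [Na+].[O-]I(=O)(=O)=O (terminal oxidant; the aldehyde oxygen is passed on through OsO4)
Why: Lemieux–Johnson cleavage (dihydroxylation then periodate) of the only alkene; 2,6-lutidine suppresses epimerisation and β-elimination of the α-branched β-alkoxy aldehyde, which is used crude, and the PMB ether is safer here than under ozone.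

Step 11
Reactants: 16 (2R)-5-[(TBS)oxy]-2-{[(4-methoxybenzyl)oxy]methyl}pentanal
Product: 17 tert-butyl{[(4S)-4-{[(4-methoxybenzyl)oxy]methyl}hex-5-yn-1-yl]oxy}dimethylsilane
Conditions: dimethyl (1-diazo-2-oxopropyl)phosphonate, K2CO3, MeOH, 0 °C to rt
Reagents that add atoms: dimethyl (1-diazo-2-oxopropyl)phosphonate, COP(=O)(OC)C(=[N+]=[N-])C(C)=O
Why: Ohira–Bestmann homologation (Seyferth–Gilbert type) converts the aldehyde into the terminal alkyne under conditions that normally leave α-branched β-alkoxy aldehydes configurationally intact; C12 keeps its arrangement (descriptor S).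

Step 12
Reactants: 17 tert-butyl{[(4S)-4-{[(4-methoxybenzyl)oxy]methyl}hex-5-yn-1-yl]oxy}dimethylsilane
Product: 19 {[(4R)-5-bromo-4-{[(4-methoxybenzyl)oxy]methyl}hex-5-en-1-yl]oxy}(tert-butyl)dimethylsilane, via alkenylalane 18 (not isolated)
Conditions: Ni(dppp)Cl2 (3 mol%), i-Bu2AlH, THF, 0 °C to rt; then NBS, 0 °C
Reagents that add atoms: N-bromosuccinimide, O=C1CCC(=O)N1Br
Why: Nickel-catalysed Markovnikov hydroalumination of a terminal alkyne puts aluminium on the internal carbon C1, and bromodealumination gives the 2-bromo-1-alkene; ethers are tolerated and boron halide reagents that could cleave the PMB ether are avoided (the descriptor of C12 changes to R only because bromine raises the priority of C1).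

Step 13
Reactants: 9 3-[(1R,2S)-2-(prop-1-en-2-yl)cyclopropyl]prop-2-yn-1-ol; 19 {[(4R)-5-bromo-4-{[(4-methoxybenzyl)oxy]methyl}hex-5-en-1-yl]oxy}(tert-butyl)dimethylsilane; 20 carbon dioxide
Product: 26 4-[(3S)-6-[(TBS)oxy]-3-{[(4-methoxybenzyl)oxy]methyl}hex-1-en-2-yl]-3-[(1R,2S)-2-(prop-1-en-2-yl)cyclopropyl]furan-2(5H)-one, via alkenylmagnesium bromide 21 (not isolated), via chloromagnesium alkoxide 22 (not isolated), via oxa-magnesacycle 23 (not isolated), via cyclic magnesium carboxylate 24 (not isolated), via hydroxy acid 25 (not isolated)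
Conditions: 19, Mg, LiCl, THF, 25–40 °C; 9, MeMgCl (1.0 equiv), THF, 0 °C; both combined (21 1.8 equiv), CuI (10 mol%), THF/toluene, 0 to 55 °C; CO2 (1 atm), −20 °C to rt; 1 M aq. HCl, 0 °C
Reagents that add atoms: none
Why: MeMgCl turns 9 into alkoxide 22, and the alkenyl group of 21 is then delivered to the alkyne carbon next to the carbinol (C2) while magnesium binds C3 from the opposite face, which gives the five-membered oxa-magnesacycle 23 (O–C10–C2=C3–Mg), with CuI speeding the transfer of the hindered alkenyl group. The closest known reaction type is the alkoxide-directed anti-carbomagnesiation of propargylic alcohols with alkenyl or aryl Grignard reagents followed by carboxylation to 3,4-disubstituted furan-2(5H)-ones. CO2 inserts into the C3–Mg bond with retention (24), and on acidification hydroxy acid 25, whose CO2H and CH2OH are held cis, closes the butenolide by 5-exo-trig attack of O10 on C11. Three bonds form (C1–C2, C3–C11, O–C11) and no stereocentre, and C12, C4 and C5 are spectators. The step needs regioselectivity (carbon to C2, not C3) and anti addition, and both come from the chelate, since only anti addition puts magnesium within reach of the alkoxide oxygen; the result is C1 cis to C4, as the later ring demands. The isopropenyl group, the cyclopropane and the ethers do not react with Grignard reagents, and the temperature is held at or below 55 °C because 23 and 26 are cis-dialkenylcyclopropanes that are kept from Cope rearrangement only by the fully substituted alkene terminus.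

Step 14
Reactants: 26 4-[(3S)-6-[(TBS)oxy]-3-{[(4-methoxybenzyl)oxy]methyl}hex-1-en-2-yl]-3-[(1R,2S)-2-(prop-1-en-2-yl)cyclopropyl]furan-2(5H)-one
Product: 28 4-[(2RS,3S)-6-[(TBS)oxy]-1-hydroxy-3-{[(4-methoxybenzyl)oxy]methyl}hexan-2-yl]-3-[(1R,2S)-2-(prop-1-en-2-yl)cyclopropyl]furan-2(5H)-one, via C8 pinacol boronate 27 (not isolated)
Conditions: CuCl (5 mol%), DPEphos (5 mol%), NaOt-Bu (10 mol%), B2pin2, MeOH, THF, rt; then NaBO3·4H2O, THF/H2O, rt
Reagents that add atoms: sodium perborate, [Na+].[O-]OB=O (oxygen on C8); bis(pinacolato)diboron, CC1(C)OB(OC1(C)C)B1OC(C)(C)C(C)(C)O1 (boron in 27 only)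
Why: Copper-boryl conjugate addition in its 1,6 mode: C2 is fully substituted, so the boryl copper attacks the open terminal carbon C8 of the dienyl lactone and leaves the unactivated isopropenyl group alone; methanol protonates the dienolate, the alkoxide returns any deconjugated isomer to C2=C3, and perborate replaces boron by hydroxyl. C1 forms here without control and is corrected in step 17.

Step 15
Reactants: 28 4-[(2RS,3S)-6-[(TBS)oxy]-1-hydroxy-3-{[(4-methoxybenzyl)oxy]methyl}hexan-2-yl]-3-[(1R,2S)-2-(prop-1-en-2-yl)cyclopropyl]furan-2(5H)-one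
Product: 29 (2RS,3S)-6-[(TBS)oxy]-3-{[(4-methoxybenzyl)oxy]methyl}-2-{5-oxo-4-[(1R,2S)-2-(prop-1-en-2-yl)cyclopropyl]-2,5-dihydrofuran-3-yl}hexanal
Conditions: Dess–Martin periodinane, pyridine, CH2Cl2, 0 °C
Reagents that add atoms: none
Why: Dess–Martin oxidation of the primary alcohol under pyridine buffering; the aldehyde, whose C1–H is acidic, is carried on without purification.

Step 16
Reactants: 29 (2RS,3S)-6-[(TBS)oxy]-3-{[(4-methoxybenzyl)oxy]methyl}-2-{5-oxo-4-[(1R,2S)-2-(prop-1-en-2-yl)cyclopropyl]-2,5-dihydrofuran-3-yl}hexanal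
Product: 31 4-[(3RS,4S)-2-hydroxy-4-{3-[(TBS)oxy]propyl}oxolan-3-yl]-3-[(1R,2S)-2-(prop-1-en-2-yl)cyclopropyl]furan-2(5H)-one, via hydroxy aldehyde 30 (not isolated)
Conditions: DDQ, CH2Cl2/pH 7 phosphate buffer, 0 °C
Reagents that add atoms: none
Why: Oxidative cleavage of the PMB ether by DDQ in wet CH2Cl2 leaves the silyl ether, the alkenes and the cyclopropane alone; the freed O13–H adds to the C8 aldehyde and closes the five-membered lactol (anomers and C1 epimers).

Step 17
Reactants: 31 4-[(3RS,4S)-2-hydroxy-4-{3-[(TBS)oxy]propyl}oxolan-3-yl]-3-[(1R,2S)-2-(prop-1-en-2-yl)cyclopropyl]furan-2(5H)-one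
Product: 32 4-[(3R,4S)-2-hydroxy-4-{3-[(TBS)oxy]propyl}oxolan-3-yl]-3-[(1R,2S)-2-(prop-1-en-2-yl)cyclopropyl]furan-2(5H)-one
Conditions: DBU (0.2 equiv), CH2Cl2, rt
Reagents that add atoms: none
Why: Base-mediated thermodynamic epimerisation through ring–chain tautomerism: the open form 30 has a C1–H acidified by the aldehyde and, across C2=C3, by the lactone carbonyl, so both C1 epimers should drain into the lactol in which the butenolide on C1 and the chain on C12 are trans on the five-membered ring; that trans arrangement is the 1R configuration of the target.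

Step 18
Reactants: 32 4-[(3R,4S)-2-hydroxy-4-{3-[(TBS)oxy]propyl}oxolan-3-yl]-3-[(1R,2S)-2-(prop-1-en-2-yl)cyclopropyl]furan-2(5H)-one
Product: 34 tricyclic diol (1R,4R,5S,8S,12S) with exocyclic methylene at C6 and hydroxyls on C8 and C13 and OTBS on C16, via aluminium alkoxide aldehyde 33 (not isolated)
Conditions: Me2AlCl (3 equiv), CH2Cl2, −78 to −20 °C; aq. potassium sodium tartrate
Reagents that add atoms: none
Why: Proposed new method: the first equivalent of Me2AlCl converts the lactol hydroxyl into an aluminium alkoxide with loss of methane, the hemiacetal opens to aldehyde 33 with aluminium on O13, further Me2AlCl activates C8=O, and the terminal carbon C7 of the isopropenyl group attacks C8 while a methyl hydrogen passes to oxygen, closing the eight-membered ring with an exocyclic methylene at C6; the closest known reaction type is the Me2AlCl-promoted type 2 intramolecular carbonyl-ene cyclisation of aldehydes, and the opening of lactols by organoaluminium reagents is known from their additions; the cis alkene and the cis cyclopropane pre-fold the chain; with the C12 branch anti to the forming C7–C8 bond and the aluminium-bound oxygen turned outward toward the methyl group that gives up hydrogen, O8 should end cis to the branch (8S), and C1 is not touched.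

Step 19
Reactants: 34 tricyclic diol (1R,4R,5S,8S,12S)
Product: 35 tricyclic C13 acetate (1R,4R,5S,8S,12S) with exocyclic methylene at C6 and free hydroxyl on C8 and OTBS on C16
Conditions: AcCl (1.1 equiv), 2,4,6-collidine, CH2Cl2, −78 °C
Reagents that add atoms: acetyl chloride, CC(Cl)=O
Why: Acylation with acetyl chloride and collidine at low temperature discriminates the primary C13 hydroxyl from the hindered secondary C8 hydroxyl.

Step 20
Reactants: 35 tricyclic C13 acetate (1R,4R,5S,8S,12S)
Product: 36 tricyclic acetate (1R,4R,5R,6S,8S,12S) with methyl on C6 and free hydroxyl on C8 and OTBS on C16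
Conditions: [Ir(cod)(PCy3)(py)]PF6 (5 mol%), H2 (1 atm), CH2Cl2, 0 °C to rt
Reagents that add atoms: none
Why: Hydroxyl-directed homogeneous hydrogenation: the cationic iridium centre binds O8 and delivers H2 to the face of the C6 methylene on which the hydroxyl sits, so the new methyl should end trans to O8 (6S); the tetrasubstituted conjugated alkene is too hindered to react and a soluble catalyst avoids hydrogenolysis of the cyclopropane.

Step 21
Reactants: 36 tricyclic acetate (1R,4R,5R,6S,8S,12S)
Product: 37 tricyclic acetate diol (1R,4R,5R,6S,8S,12S) with hydroxyls on C8 and C16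
Conditions: HF·pyridine, pyridine, THF, 0 °C to rt
Reagents that add atoms: none
Why: Buffered fluoride cleavage of the primary silyl ether; acetate and lactone are stable to HF·pyridine.

Step 22
Reactants: 37 tricyclic acetate diol (1R,4R,5R,6S,8S,12S)
Product: 38 tricyclic acetate aldehyde (1R,4R,5R,6S,8S,12S) with C16 as CHO and free hydroxyl on C8
Conditions: TEMPO (10 mol%), PhI(OAc)2, CH2Cl2, rt
Reagents that add atoms: none
Why: Nitroxyl-catalysed oxidation is selective for the primary alcohol and leaves the hindered secondary C8 hydroxyl.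

Step 23
Reactants: 38 tricyclic acetate aldehyde (1R,4R,5R,6S,8S,12S)
Product: 39 CNP0267808.2 (1R,4R,5R,6S,8S,12S)
Conditions: i-PrPPh3I, n-BuLi, THF, −78 to 0 °C (ylide 2.2 equiv, aldehyde added at −78 °C)
Reagents that add atoms: isopropyltriphenylphosphonium iodide, CC(C)[P+](c1ccccc1)(c1ccccc1)c1ccccc1.[I-]
Why: Wittig olefination with the non-stabilised isopropylidene ylide; aldehydes react at −78 °C much faster than esters, one equivalent of ylide is sacrificed to the free hydroxyl, and no stereocentre or alkene geometry is at stake.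

## Compound list

1 | (S)-but-3-yn-2-ol | C[C@H](O)C#C | starting material
2 | (S)-4-iodobut-3-yn-2-ol | C[C@H](O)C#CI | intermediate
3 | (2S,3Z)-4-iodobut-3-en-2-ol | C[C@H](O)/C=C\I | intermediate
4 | tert-butyldimethyl(prop-2-yn-1-yloxy)silane | C#CCO[Si](C)(C)C(C)(C)C | starting material
5 | (2S,3Z)-7-[(TBS)oxy]hept-3-en-5-yn-2-ol | C[C@H](O)/C=C\C#CCO[Si](C)(C)C(C)(C)C | intermediate
6 | (1S)-1-[(1S,2R)-2-{3-[(TBS)oxy]prop-1-yn-1-yl}cyclopropyl]ethan-1-ol | CC(C)(C)[Si](C)(C)OCC#C[C@@H]1C[C@@H]1[C@H](C)O | intermediate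
7 | 1-[(1S,2R)-2-{3-[(TBS)oxy]prop-1-yn-1-yl}cyclopropyl]ethan-1-one | CC(C)(C)[Si](C)(C)OCC#C[C@@H]1C[C@@H]1C(C)=O | intermediate
8 | tert-butyldimethyl({3-[(1R,2S)-2-(prop-1-en-2-yl)cyclopropyl]prop-2-yn-1-yl}oxy)silane | CC(C)(C)[Si](C)(C)OCC#C[C@@H]1C[C@@H]1C(C)=C | intermediate
9 | 3-[(1R,2S)-2-(prop-1-en-2-yl)cyclopropyl]prop-2-yn-1-ol | OCC#C[C@@H]1C[C@@H]1C(C)=C | intermediate
10 | (E)-1,4-dibromobut-2-ene | BrC/C=C/CBr | starting material
11 | (4-methoxyphenyl)methanol | COc1ccc(CO)cc1 | starting material
12 | 1-({[(2E)-4-bromobut-2-en-1-yl]oxy}methyl)-4-methoxybenzene | COc1ccc(COC/C=C/CBr)cc1 | intermediate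
13 | (3-bromopropoxy)(tert-butyl)dimethylsilane | CC(C)(C)[Si](C)(C)OCCCBr | starting material
14 | {3-[(TBS)oxy]propyl}magnesium bromide | CC(C)(C)[Si](C)(C)OCCC[Mg]Br | intermediate
15 | tert-butyl{[(4S)-4-{[(4-methoxybenzyl)oxy]methyl}hex-5-en-1-yl]oxy}dimethylsilane | COc1ccc(COC[C@@H](CCCO[Si](C)(C)C(C)(C)C)C=C)cc1 | intermediate
16 | (2R)-5-[(TBS)oxy]-2-{[(4-methoxybenzyl)oxy]methyl}pentanal | COc1ccc(COC[C@@H](CCCO[Si](C)(C)C(C)(C)C)C=O)cc1 | intermediate
17 | tert-butyl{[(4S)-4-{[(4-methoxybenzyl)oxy]methyl}hex-5-yn-1-yl]oxy}dimethylsilane | COc1ccc(COC[C@@H](CCCO[Si](C)(C)C(C)(C)C)C#C)cc1 | intermediate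
18 | diisobutyl[(3R)-6-[(TBS)oxy]-3-{[(4-methoxybenzyl)oxy]methyl}hex-1-en-2-yl]alane | COc1ccc(COC[C@@H](CCCO[Si](C)(C)C(C)(C)C)C(=C)[Al](CC(C)C)CC(C)C)cc1 | intermediate
19 | {[(4R)-5-bromo-4-{[(4-methoxybenzyl)oxy]methyl}hex-5-en-1-yl]oxy}(tert-butyl)dimethylsilane | COc1ccc(COC[C@@H](CCCO[Si](C)(C)C(C)(C)C)C(=C)Br)cc1 | intermediate
20 | carbon dioxide | O=C=O | starting material
21 | [(3R)-6-[(TBS)oxy]-3-{[(4-methoxybenzyl)oxy]methyl}hex-1-en-2-yl]magnesium bromide | COc1ccc(COC[C@@H](CCCO[Si](C)(C)C(C)(C)C)C(=C)[Mg]Br)cc1 | intermediate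
22 | chloromagnesium 3-[(1R,2S)-2-(prop-1-en-2-yl)cyclopropyl]prop-2-yn-1-olate | Cl[Mg]OCC#C[C@@H]1C[C@@H]1C(C)=C | intermediate
23 | oxa-magnesacycle (1-oxa-2-magnesacyclopent-3-ene with the cyclopropyl group on C3 and the side-chain alkenyl group on C4) | COc1ccc(COC[C@@H](CCCO[Si](C)(C)C(C)(C)C)C(=C)C2=C([Mg]OC2)[C@@H]2C[C@@H]2C(C)=C)cc1 | intermediate
24 | cyclic magnesium carboxylate–alkoxide of hydroxy acid 25 | COc1ccc(COC[C@@H](CCCO[Si](C)(C)C(C)(C)C)C(=C)C2=C(C(=O)O[Mg]OC2)[C@@H]2C[C@@H]2C(C)=C)cc1 | intermediate
25 | (2Z,4S)-7-[(TBS)oxy]-3-(hydroxymethyl)-4-{[(4-methoxybenzyl)oxy]methyl}-2-[(1R,2S)-2-(prop-1-en-2-yl)cyclopropyl]-... acid, i.e. the open hydroxy acid of 26 with CO2H and CH2OH cis | COc1ccc(COC[C@@H](CCCO[Si](C)(C)C(C)(C)C)C(=C)/C(CO)=C(/C(O)=O)[C@@H]2C[C@@H]2C(C)=C)cc1 | intermediate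
26 | 4-[(3S)-6-[(TBS)oxy]-3-{[(4-methoxybenzyl)oxy]methyl}hex-1-en-2-yl]-3-[(1R,2S)-2-(prop-1-en-2-yl)cyclopropyl]furan-2(5H)-one | COc1ccc(COC[C@@H](CCCO[Si](C)(C)C(C)(C)C)C(=C)C2=C(C(=O)OC2)[C@@H]2C[C@@H]2C(C)=C)cc1 | intermediate
27 | 4-[(2RS,3S)-6-[(TBS)oxy]-3-{[(4-methoxybenzyl)oxy]methyl}-1-(4,4,5,5-tetramethyl-1,3,2-dioxaborolan-2-yl)hexan-2-yl]-3-[(1R,2S)-2-(prop-1-en-2-yl)cyclopropyl]furan-2(5H)-one | COc1ccc(COC[C@@H](CCCO[Si](C)(C)C(C)(C)C)C(CB3OC(C)(C)C(C)(C)O3)C2=C(C(=O)OC2)[C@@H]2C[C@@H]2C(C)=C)cc1 | intermediate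
28 | 4-[(2RS,3S)-6-[(TBS)oxy]-1-hydroxy-3-{[(4-methoxybenzyl)oxy]methyl}hexan-2-yl]-3-[(1R,2S)-2-(prop-1-en-2-yl)cyclopropyl]furan-2(5H)-one | COc1ccc(COC[C@@H](CCCO[Si](C)(C)C(C)(C)C)C(CO)C2=C(C(=O)OC2)[C@@H]2C[C@@H]2C(C)=C)cc1 | intermediate
29 | (2RS,3S)-6-[(TBS)oxy]-3-{[(4-methoxybenzyl)oxy]methyl}-2-{5-oxo-4-[(1R,2S)-2-(prop-1-en-2-yl)cyclopropyl]-2,5-dihydrofuran-3-yl}hexanal | COc1ccc(COC[C@@H](CCCO[Si](C)(C)C(C)(C)C)C(C=O)C2=C(C(=O)OC2)[C@@H]2C[C@@H]2C(C)=C)cc1 | intermediate
30 | (2RS,3S)-6-[(TBS)oxy]-3-(hydroxymethyl)-2-{5-oxo-4-[(1R,2S)-2-(prop-1-en-2-yl)cyclopropyl]-2,5-dihydrofuran-3-yl}hexanal | OC[C@@H](CCCO[Si](C)(C)C(C)(C)C)C(C=O)C2=C(C(=O)OC2)[C@@H]2C[C@@H]2C(C)=C | intermediate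
31 | 4-[(3RS,4S)-2-hydroxy-4-{3-[(TBS)oxy]propyl}oxolan-3-yl]-3-[(1R,2S)-2-(prop-1-en-2-yl)cyclopropyl]furan-2(5H)-one (anomers) | OC1OC[C@@H](CCCO[Si](C)(C)C(C)(C)C)C1C2=C(C(=O)OC2)[C@@H]2C[C@@H]2C(C)=C | intermediate
32 | 4-[(3R,4S)-2-hydroxy-4-{3-[(TBS)oxy]propyl}oxolan-3-yl]-3-[(1R,2S)-2-(prop-1-en-2-yl)cyclopropyl]furan-2(5H)-one (trans lactol, anomers) | OC1OC[C@@H](CCCO[Si](C)(C)C(C)(C)C)[C@@H]1C2=C(C(=O)OC2)[C@@H]2C[C@@H]2C(C)=C | intermediate
33 | chloro(methyl)aluminium alkoxide (on O13) of the (2R,3S) hydroxy aldehyde 30 | C[Al](Cl)OC[C@@H](CCCO[Si](C)(C)C(C)(C)C)[C@@H](C=O)C2=C(C(=O)OC2)[C@@H]2C[C@@H]2C(C)=C | intermediate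
34 | tricyclic diol (1R,4R,5S,8S,12S): cyclopropane-fused cyclooctene butenolide with C6 exocyclic methylene, hydroxyls on C8 and C13, OTBS on C16 | OC[C@@H](CCCO[Si](C)(C)C(C)(C)C)[C@@H]1C2=C(C(=O)OC2)[C@@H]2C[C@@H]2C(=C)C[C@@H]1O | intermediate
35 | tricyclic C13 acetate (1R,4R,5S,8S,12S): as 34 with OAc on C13 | CC(=O)OC[C@@H](CCCO[Si](C)(C)C(C)(C)C)[C@@H]1C2=C(C(=O)OC2)[C@@H]2C[C@@H]2C(=C)C[C@@H]1O | intermediate
36 | tricyclic acetate (1R,4R,5R,6S,8S,12S): methyl on C6, hydroxyl on C8, OAc on C13, OTBS on C16 | CC(=O)OC[C@@H](CCCO[Si](C)(C)C(C)(C)C)[C@@H]1C2=C(C(=O)OC2)[C@@H]2C[C@@H]2[C@@H](C)C[C@@H]1O | intermediate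
37 | tricyclic acetate diol (1R,4R,5R,6S,8S,12S): as 36 with free hydroxyl on C16 | CC(=O)OC[C@@H](CCCO)[C@@H]1C2=C(C(=O)OC2)[C@@H]2C[C@@H]2[C@@H](C)C[C@@H]1O | intermediate
38 | tricyclic acetate aldehyde (1R,4R,5R,6S,8S,12S): as 37 with C16 as CHO | CC(=O)OC[C@@H](CCC=O)[C@@H]1C2=C(C(=O)OC2)[C@@H]2C[C@@H]2[C@@H](C)C[C@@H]1O | intermediate
39 | CNP0267808.2 (1R,4R,5R,6S,8S,12S) | CC(=O)OC[C@@H](CCC=C(C)C)[C@@H]1C2=C(C(=O)OC2)[C@@H]2C[C@@H]2[C@@H](C)C[C@@H]1O | target

## Step count and least certain steps

Total: 23 steps. Longest linear sequence: 18 steps (steps 1–7, 13, 14–23). The side-chain branch (steps 8–12) is 5 steps.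

**Step 18 (lactol ene closure, proposed new method).**
- What may go wrong: the aluminium hemiacetal ionises to an oxocarbenium ion that closes by a Prins path to a cyclic ether; a methyl group transfers from aluminium to the aldehyde; a hydride shifts within the aluminium alkoxide; or the facial selectivity at C8 is poor, because medium-ring transition states are hard to rank.
- Fallback with known chemistry, from 32: oxidation with TEMPO/PhI(OAc)2 gives the trans lactone F1. Opening with Me(MeO)NH·HCl and Me3Al gives the hydroxy Weinreb amide F2. Ac2O/pyridine gives the acetate F3. Cp2Zr(H)Cl reduces the amide, and not the esters, to the acetoxy aldehyde F4, an ordinary substrate for the Me2AlCl type 2 ene reaction. This rejoins the route at 35.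
- If the closure (from 32 or from F4) favours the C8 epimer F5, Mitsunobu inversion with chloroacetic acid (PPh3, DIAD) gives the chloroacetate F6, and thiourea/NaHCO3 releases 35.

**Step 13 (key step).**
- What may go wrong: slow transfer of the α-branched alkenyl group, so that 21 is lost to protonation or coupling before it adds; or thermal Cope rearrangement of the cis-dialkenylcyclopropane if heating is prolonged.
- Fallback, from 9: ClCO2Me/pyridine gives the propargylic carbonate F7. Palladium-catalysed carbonylation (Pd(OAc)2, PPh3, CO, MeOH) gives the allenoate F8. Iodolactonisation with I2 gives the 4-iodobutenolide F9. Negishi coupling (Pd(PPh3)4) with the alkenylzinc chloride F10, made from 19 with t-BuLi and ZnCl2, gives 26.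

**Step 14 (1,6-borylation).**
- What may go wrong: low conversion at the hindered diene, copper-boryl attack on the isopropenylcyclopropane with ring opening, or methanolysis of the lactone.
- Fallback, from 26: base-catalysed 1,6-addition of PhSH (Et3N) gives the sulfide F11. NaIO4 gives the sulfoxide F12. Pummerer rearrangement ((CF3CO)2O, 2,6-lutidine, then aq. NaHCO3) gives aldehyde 29 directly.

**Step 17 (C1 equilibration).**
- What may go wrong: too small a thermodynamic preference at the lactol level, or base-induced loss of the hydroxy aldehyde by aldol reaction or double-bond migration.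
- Fallback, from 31: TEMPO/PhI(OAc)2 gives the lactone as a C1 epimer mixture F13. Here C1 is the α-carbon of a γ-lactone, and DBU should bring it more completely to the trans lactone F1. F1 continues through F2–F4 as described for step 18 and rejoins at 35.

**Step 20 (directed hydrogenation).**
- What may go wrong: metal-hydride migration of the exocyclic alkene into the ring, opening of the alkenylcyclopropane, or weak direction by O8.
- Fallback, from 35: metal-free diimide reduction (2-nitrobenzenesulfonohydrazide, Et3N) gives 36. The face is then chosen by the shape of the ring and not by the hydroxyl. No new compound is made (F0).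

**Step 23 (Wittig).**
- What may go wrong: the basic ylide deprotonates C10 of the butenolide, or deprotonates O8–H with acetyl migration from O13.
- Fallback, from 38: non-basic methylenation with Zn/CH2Br2/TiCl4 gives the terminal alkene F14. Cross-metathesis with 2-methylbut-2-ene and the second-generation Grubbs catalyst (H2IMes)(PCy3)Cl2Ru=CHPh gives 39.

## Further compounds

F1 | step 18 | trans lactone: (3R,4S)-4-{3-[(TBS)oxy]propyl}-3-{5-oxo-4-[(1R,2S)-2-(prop-1-en-2-yl)cyclopropyl]-2,5-dihydrofuran-3-yl}oxolan-2-one | O=C1OC[C@@H](CCCO[Si](C)(C)C(C)(C)C)[C@@H]1C2=C(C(=O)OC2)[C@@H]2C[C@@H]2C(C)=C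
F2 | step 18 | hydroxy Weinreb amide (C8 as N-methoxy-N-methylamide, free hydroxyl on C13; 1R,12S) | OC[C@@H](CCCO[Si](C)(C)C(C)(C)C)[C@@H](C(=O)N(C)OC)C2=C(C(=O)OC2)[C@@H]2C[C@@H]2C(C)=C
F3 | step 18 | acetoxy Weinreb amide (as F2 with OAc on C13) | CC(=O)OC[C@@H](CCCO[Si](C)(C)C(C)(C)C)[C@@H](C(=O)N(C)OC)C2=C(C(=O)OC2)[C@@H]2C[C@@H]2C(C)=C
F4 | step 18 | acetoxy aldehyde (C8 as CHO, OAc on C13; 1R,12S) | CC(=O)OC[C@@H](CCCO[Si](C)(C)C(C)(C)C)[C@@H](C=O)C2=C(C(=O)OC2)[C@@H]2C[C@@H]2C(C)=C
F5 | step 18 | C8 epimer of 35 | CC(=O)OC[C@@H](CCCO[Si](C)(C)C(C)(C)C)[C@@H]1C2=C(C(=O)OC2)[C@@H]2C[C@@H]2C(=C)C[C@H]1O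
F6 | step 18 | C8 chloroacetate of 35 | CC(=O)OC[C@@H](CCCO[Si](C)(C)C(C)(C)C)[C@@H]1C2=C(C(=O)OC2)[C@@H]2C[C@@H]2C(=C)C[C@@H]1OC(=O)CCl
F7 | step 13 | methyl 3-[(1R,2S)-2-(prop-1-en-2-yl)cyclopropyl]prop-2-yn-1-yl carbonate | COC(=O)OCC#C[C@@H]1C[C@@H]1C(C)=C
F8 | step 13 | methyl 2-[(1R,2S)-2-(prop-1-en-2-yl)cyclopropyl]buta-2,3-dienoate | COC(=O)C(=C=C)[C@@H]1C[C@@H]1C(C)=C
F9 | step 13 | 4-iodo-3-[(1R,2S)-2-(prop-1-en-2-yl)cyclopropyl]furan-2(5H)-one | IC1=C(C(=O)OC1)[C@@H]1C[C@@H]1C(C)=C
F10 | step 13 | [(3R)-6-[(TBS)oxy]-3-{[(4-methoxybenzyl)oxy]methyl}hex-1-en-2-yl]zinc chloride | COc1ccc(COC[C@@H](CCCO[Si](C)(C)C(C)(C)C)C(=C)[Zn]Cl)cc1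
F11 | step 14 | C8 phenyl sulfide of the butenolide (C1 epimers) | COc1ccc(COC[C@@H](CCCO[Si](C)(C)C(C)(C)C)C(CSc3ccccc3)C2=C(C(=O)OC2)[C@@H]2C[C@@H]2C(C)=C)cc1
F12 | step 14 | C8 phenyl sulfoxide of the butenolide (C1 and sulfur epimers) | COc1ccc(COC[C@@H](CCCO[Si](C)(C)C(C)(C)C)C(CS(=O)c3ccccc3)C2=C(C(=O)OC2)[C@@H]2C[C@@H]2C(C)=C)cc1
F13 | step 17 | lactone as C1 epimer mixture (C1 epimers of F1) | O=C1OC[C@@H](CCCO[Si](C)(C)C(C)(C)C)C1C2=C(C(=O)OC2)[C@@H]2C[C@@H]2C(C)=C
F0 | step 20 | none | none
F14 | step 23 | terminal alkene: as 39 with CH=CH2 in place of CH=C(CH3)2 | CC(=O)OC[C@@H](CCC=C)[C@@H]1C2=C(C(=O)OC2)[C@@H]2C[C@@H]2[C@@H](C)C[C@@H]1O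
A1 | alternative 1 | (4S)-4-(acetoxymethyl)-8-methylnon-7-en-2-yn-1-yl ester of the cyclopropane-fused 5-methyl-3-oxocyclohexane-2-carboxylic acid (3-oxobicyclo[4.1.0]heptane-2-carboxylate) | CC(=O)OC[C@@H](CCC=C(C)C)C#CCOC(=O)C1[C@@H]2C[C@@H]2[C@@H](C)CC1=O
A2 | alternative 1 | C8 ketone of the target skeleton (C1 epimers) | CC(=O)OC[C@@H](CCC=C(C)C)C1C2=C(C(=O)OC2)[C@@H]2C[C@@H]2[C@@H](C)CC1=O
A3 | alternative 2 | acetoxy aldehyde (C8 as CHO, OAc on C13, OTBS on C16; same constitution as F4) | CC(=O)OC[C@@H](CCCO[Si](C)(C)C(C)(C)C)[C@@H](C=O)C2=C(C(=O)OC2)[C@@H]2C[C@@H]2C(C)=C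
A4 | alternative 2 | C6-methylene cyclooctanol (same constitution as 35) | CC(=O)OC[C@@H](CCCO[Si](C)(C)C(C)(C)C)[C@@H]1C2=C(C(=O)OC2)[C@@H]2C[C@@H]2C(=C)C[C@@H]1O
A5 | alternative 3 | cyclopropene | C1=CC1
A6 | alternative 3 | isopropenylmagnesium bromide | CC(=C)[Mg]Br
A7 | alternative 3 | 3-bromobutenolide with the C1 side chain and C8 as dimethyl acetal | CC(=O)OC[C@@H](CCCO[Si](C)(C)C(C)(C)C)[C@@H](C(OC)OC)C1=C(Br)C(=O)OC1
A8 | alternative 3 | cis-isopropenylcyclopropyl butenolide with C8 as dimethyl acetal | CC(=O)OC[C@@H](CCCO[Si](C)(C)C(C)(C)C)[C@@H](C(OC)OC)C1=C(C(=O)OC1)[C@@H]1C[C@@H]1C(C)=C
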